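Which flask makes the most target from the same charges, and does a warm stage followed by cold days keep the gain of the cold?

| flask | solid substrate | partner | second substrate | catalyst | temperature | remark | time |
|---|---|---|---|---|---|---|---|
| north-west | 13 mM | 20 mM | 20 mM | 0.20 mM | −5 °C | run made earlier |  |
| south | 30 mM | 20 mM | 20 mM | 0.20 mM | 17 °C | run made earlier |  |
| birch | 20 mM | 20.0 mM | 20.0 mM | 0.20 mM | −15 °C |  | 25 d |
| elm | 20 mM | 20.0 mM | 20.0 mM | 0.20 mM | 5 °C |  | 25 d |
| larch | 20 mM | 20.0 mM | 20.0 mM | 0.20 mM |  | at 25 °C until 20 d, from then on at −15 °C | 25 d |
| cedar | 20 mM | 20.0 mM | 20.0 mM | 0.20 mM | 25 °C |  | 25 d |

- the flask that comes out highest in amount of target, in percent of the solid substrate charged, or "all alike" when all lie within 1.5 percentage points (birch / elm / larch / cedar / all alike)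
- target at the end, in percent of the solid substrate charged, birch
- target at the end, in percent of the solid substrate charged, elm
- target at the end, in percent of the solid substrate charged, larch
- target at the end, in percent of the solid substrate charged, cedar

| north-west: time / d | north-west: target / % | south: time / d | south: target / % |
|---|---|---|---|
| 1.67 | 14.0 | 0.500 | 3.3 |
| 5.00 | 22.0 | 1.67 | 4.6 |
| 8.00 | 22.8 | 2.50 | 5.5 |
| 12.0 | 23.9 | 4.00 | 4.5 |

(standard deviation of a reading: 0.5 percentage points)

- solid, in amounts per volume of the solution: solid substrate
- what was read earlier has a scatter of 0.5 percentage points, one standard deviation
- at the start none of the solid substrate is in solution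
- what has only dissolved of solid substrate counts as not reacted

The reckoning here keeps a ledger of partner as the limiting reagent and books one partner for each target. In the north-west run the last reading gives 3.11 mM of target from 20 mM of partner, so 16.9 mM stands in another entry, and second substrate, charged equally, is the likely claimant. That run's entry is 15.5% of the partner. The south run, from 1.67 d on, averages 4.87% of its solid substrate in the readings, which books 7.30% of the partner. This is the partner share: target at the plateau over partner charged, here at 17 °C.

The south run holds more solid substrate than the north-west run, yet its share is smaller, so the reckoning here reads the share as falling with temperature, although the two runs differ in both settings. The south run also levels off by 2.50 d, sooner than the north-west run at 5.00 d.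

For larch, 25 °C lies above the south run's temperature, and the warm stage of 20 d is much longer than the south run's levelling time. The reckoning here therefore assumes that the target of larch is made before the chill and stays at that level through the cold days. Larch should then stay near cedar, at about 7.30% of its solid substrate, while birch, the flask kept coldest throughout, should lead.

The forecast names birch, with 22% for birch, 11% for elm, 14% for larch and 5.7% for cedar. On larch it says “The data cannot separate these”, and its value lies above the reckoning here.

Larch ends at 6.73%, elm at 11.6%, and birch comes out highest at 18.2%.

    second substrate + partner + catalyst → catalyst + second product (k = 1.87 × 10⁵ /M²/h, Ea = 39.0 kJ/mol)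
    partner ⇌ dormant form (K = 19.0, k = 0.0186 /h, Ea = 110 kJ/mol, ΔH = −36.0 kJ/mol)
    starting material + partner + catalyst → catalyst + target (k = 1.25 × 10⁵ /M²/h, Ea = 38.0 kJ/mol)
    solid substrate ⇌ starting material, rate k4*(cs4 - [starting material]) while solid is left; crystals form when [starting material] > cs4 (solubility = 6.80 mM, k = 0.0353 /h)
    (constants at 25 °C)

At the change of temperature, larch already held target at 6.72% of its solid substrate, second product at 17.9 mM and dormant form at 0.714 mM, with partner down to 0.0132% of its own charge. At 25.0 d its target stands at 6.73%. The south share of 7.30%, put on the charges of cedar, gives 7.30%, and cedar stands at 6.97% at 25.0 d, then at 9.21% at 250 d, when its dormant form has gone from 0.641 mM to 0.00474 mM.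

(The data come from a simulation for substances that don't exist; scatter was added.)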